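**Plan**
1. Retrosynthesis: the two benzyl ethers are cut last (hydrogenolysis). Before that, one operation cuts both the C2–C1' bond between pyrone ring C and ring B and the CH2–CH2 bond of the eight-membered oxocine ring. This gives 3-methylchromone 5 and di-iodide 10; 5 goes back to acetophenone 1 and 10 to 3-(benzyloxy)phenol 6.
2. Enabling feature: the C2=C3 enol-ether bond of ring C with its 3-methyl group. After syn-arylpalladation at C2, H-2 is anti to palladium, so the methyl group loses hydrogen and becomes an exocyclic enone CH2. The O–CMe2–CH2–I unit on ring B (primary iodide, no β-hydrogen, no SN2) then adds to that CH2 as a radical/alkylpalladium.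
3. Forward order: ring C (enaminone iodocyclisation, methyl Suzuki–Miyaura); ring B side chain (iodination, O-alkylation, reduction, iodination); the domino Heck annulation closes the oxocine ring; debenzylation.
4. Stereochemistry: the target has no stereocentre. C2 of intermediate 11 forms racemic and is flattened again by the last β-hydride elimination.

Key step: step 8

Assumption: 1 and 6 are bought; in step 1 only one of the two equivalent hydroxyls of 1 is expected to react, because the other stays hydrogen-bonded to the ketone.

**Step 1**
Reactants: 1 1-(2,6-dihydroxy-4-methoxyphenyl)ethan-1-one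
Product: 2 1-[2-(benzyloxy)-6-hydroxy-4-methoxyphenyl]ethan-1-one
Conditions: BnBr (1.05 equiv), K2CO3, acetone, reflux
Reagents that add atoms: benzyl bromide BrCc1ccccc1
Why: Williamson ether synthesis; after the first alkylation the remaining hydroxyl is chelated to the acetyl oxygen and should react much more slowly.

**Step 2**
Reactants: 2 1-[2-(benzyloxy)-6-hydroxy-4-methoxyphenyl]ethan-1-one
Product: 4 5-(benzyloxy)-3-iodo-7-methoxy-4H-chromen-4-one, via enaminone 3 (not isolated)
Conditions: DMF-DMA, 95 °C; evaporate; I2, CHCl3, rt
Reagents that add atoms: N,N-dimethylformamide dimethyl acetal COC(OC)N(C)C; iodine II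
Why: Enaminone formation followed by iodine-induced cyclisation (α-iodination, attack of the phenol oxygen, loss of dimethylamine) is the standard entry to 3-iodochromones and builds pyrone ring C.

**Step 3**
Reactants: 4 5-(benzyloxy)-3-iodo-7-methoxy-4H-chromen-4-one
Product: 5 5-(benzyloxy)-7-methoxy-3-methyl-4H-chromen-4-one
Conditions: MeB(OH)2, Pd(dppf)Cl2 (5 mol %), K2CO3, 1,4-dioxane/H2O 10:1, 90 °C
Reagents that add atoms: methylboronic acid CB(O)O
Why: Suzuki–Miyaura methylation of an electron-poor vinylic iodide; mild carbonate base and short heating should limit opening of the pyrone ring.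

**Step 4**
Reactants: 6 3-(benzyloxy)phenol
Product: 7 5-(benzyloxy)-2-iodophenol
Conditions: I2, NaHCO3, THF/H2O, 0 °C to rt
Reagents that add atoms: iodine II
Why: Electrophilic aromatic iodination of the phenoxide; the position ortho to OH and para to OBn is doubly activated and less hindered than the position between the two oxygens.

**Step 5**
Reactants: 7 5-(benzyloxy)-2-iodophenol
Product: 8 ethyl 2-[5-(benzyloxy)-2-iodophenoxy]-2-methylpropanoate
Conditions: ethyl 2-bromo-2-methylpropanoate (1.5 equiv), Cs2CO3, DMF, 60 °C
Reagents that add atoms: ethyl 2-bromo-2-methylpropanoate CCOC(=O)C(C)(C)Br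
Why: Williamson-type O-alkylation with a tertiary α-bromo ester, the usual way to 2-aryloxy-2-methylpropanoates; the caesium phenoxide in DMF should favour substitution over elimination.

**Step 6**
Reactants: 8 ethyl 2-[5-(benzyloxy)-2-iodophenoxy]-2-methylpropanoate
Product: 9 2-[5-(benzyloxy)-2-iodophenoxy]-2-methylpropan-1-ol
Conditions: i-Bu2AlH (2.5 equiv), CH2Cl2, −78 to 0 °C; aq. potassium sodium tartrate
Reagents that add atoms: none
Why: Hydride reduction of the ester to the primary alcohol; the aryl iodide and the benzyl ether should be inert to i-Bu2AlH at low temperature.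

**Step 7**
Reactants: 9 2-[5-(benzyloxy)-2-iodophenoxy]-2-methylpropan-1-ol
Product: 10 4-(benzyloxy)-1-iodo-2-[(1-iodo-2-methylpropan-2-yl)oxy]benzene
Conditions: PPh3, I2, imidazole, toluene, 80 °C
Reagents that add atoms: iodine II
Why: Appel-type iodination; the alkoxyphosphonium leaving group should allow iodide to substitute even at this neopentyl-like carbon on heating.

**Step 8**
Reactants: 10 4-(benzyloxy)-1-iodo-2-[(1-iodo-2-methylpropan-2-yl)oxy]benzene; 5 5-(benzyloxy)-7-methoxy-3-methyl-4H-chromen-4-one
Product: 12 cyclointegrin dibenzyl ether (benzyl on O-5 and on O-4'), via 3-methylideneflavanone 11 (not isolated)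
Conditions: 5 (1.3 equiv), Pd(dppf)Cl2 (10 mol %), Cy2NMe (3 equiv), PhCF3, 110 °C, degassed
Reagents that add atoms: none
Why: Proposed new method: zerovalent palladium should add first to the aryl C–I bond of 10 (the primary C–I bond on the CMe2 carbon is neopentyl-like and cannot undergo two-electron oxidative addition), and the arylpalladium iodide should then add syn across the C2=C3 bond of pyrone ring C of 5 with the aryl group on C2, the unsubstituted carbon that is at once the enone β-carbon and the oxygen-bearing carbon; the closest known reaction type is the Mizoroki–Heck arylation of cyclic enones and enol ethers. After this syn addition H-2 lies anti to palladium on C3, so only a hydrogen of the 3-methyl group can leave by syn β-hydride elimination, which should give the exocyclic enone 11 and return zerovalent palladium. The catalyst then activates the remaining primary C–I bond by single-electron transfer, as in palladium-catalysed Heck-type cyclisations of unactivated alkyl iodides, and the nucleophilic primary radical (no β-hydrogen, so no alkene loss) should attack the terminal CH2 of the enone in an 8-endo-trig closure of the oxocine ring, the 7-exo mode being disfavoured because it opposes the polarity of the acceptor and would join two quaternary carbons. The C3 radical is captured as a palladium enolate that can sit syn to H-2, and β-hydride elimination (or elimination into the bridge followed by hydride re-addition) should restore the aromatic γ-pyrone, erasing the only stereocentre, C2 of 11, which is formed racemic and needs no control. The step needs aryl-before-alkyl activation and methyl-before-H-2 elimination, both set by the substrate (sp2 against neopentyl C–I, anti H-2), and closure before palladium hydride moves the exocyclic double bond of 11 into the ring. An amine base without carboxylate is used so that concerted metalation of the gem-dimethyl C–H bonds, which would end in a dihydrobenzofuran, is not opened.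

**Step 9**
Reactants: 12 cyclointegrin dibenzyl ether
Product: 13 cyclointegrin
Conditions: H2 (1 atm), Pd/C (10 wt %), EtOAc/MeOH, rt
Reagents that add atoms: none
Why: Hydrogenolysis of both aryl benzyl ethers; the tetrasubstituted C2=C3 bond of the pyrone and the tertiary alkyl aryl ether of the oxocine ring should survive these neutral conditions.

**Compound list**
1 | 1-(2,6-dihydroxy-4-methoxyphenyl)ethan-1-one | CC(=O)c1c(O)cc(OC)cc1O | starting material
2 | 1-[2-(benzyloxy)-6-hydroxy-4-methoxyphenyl]ethan-1-one | CC(=O)c1c(O)cc(OC)cc1OCc1ccccc1 | intermediate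
3 | (E)-1-[2-(benzyloxy)-6-hydroxy-4-methoxyphenyl]-3-(dimethylamino)prop-2-en-1-one (enaminone, not isolated) | CN(C)/C=C/C(=O)c1c(O)cc(OC)cc1OCc1ccccc1 | intermediate
4 | 5-(benzyloxy)-3-iodo-7-methoxy-4H-chromen-4-one | COc1cc(OCc2ccccc2)c2c(=O)c(I)coc2c1 | intermediate
5 | 5-(benzyloxy)-7-methoxy-3-methyl-4H-chromen-4-one | COc1cc(OCc2ccccc2)c2c(=O)c(C)coc2c1 | intermediate
6 | 3-(benzyloxy)phenol | Oc1cccc(OCc2ccccc2)c1 | starting material
7 | 5-(benzyloxy)-2-iodophenol | Oc1cc(OCc2ccccc2)ccc1I | intermediate
8 | ethyl 2-[5-(benzyloxy)-2-iodophenoxy]-2-methylpropanoate | CCOC(=O)C(C)(C)Oc1cc(OCc2ccccc2)ccc1I | intermediate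
9 | 2-[5-(benzyloxy)-2-iodophenoxy]-2-methylpropan-1-ol | OCC(C)(C)Oc1cc(OCc2ccccc2)ccc1I | intermediate
10 | 4-(benzyloxy)-1-iodo-2-[(1-iodo-2-methylpropan-2-yl)oxy]benzene | ICC(C)(C)Oc1cc(OCc2ccccc2)ccc1I | intermediate
11 | racemic 5-(benzyloxy)-2-{4-(benzyloxy)-2-[(1-iodo-2-methylpropan-2-yl)oxy]phenyl}-7-methoxy-3-methylidene-2,3-dihydro-4H-chromen-4-one (not isolated) | COc1cc(OCc2ccccc2)c2C(=O)C(=C)C(Oc2c1)c1ccc(OCc2ccccc2)cc1OC(C)(C)CI | intermediate
12 | cyclointegrin dibenzyl ether: the target with benzyl ethers at O-5 and O-4' | COc1cc(OCc2ccccc2)c2c(=O)c3c(oc2c1)-c1ccc(OCc2ccccc2)cc1OC(C)(C)CC3 | intermediate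
13 | cyclointegrin: 5,4'-dihydroxy-7-methoxyflavone with C3 and the 2'-oxygen bridged by CH2CH2C(CH3)2 | COc1cc(O)c2c(=O)c3c(oc2c1)-c1ccc(O)cc1OC(C)(C)CC3 | target

**Totals**
Total steps: 9. Longest linear sequence: 6 steps (steps 4, 5, 6, 7, 8, 9).

**Steps most likely to fail**

Step 8. Migratory insertion of the hindered arylpalladium into the trisubstituted C2=C3 bond may be too slow, so that hydrodeiodination or early single-electron activation of the alkyl iodide takes over. Palladium hydride may also move the exocyclic double bond of 11 into the ring before the radical closure. The fallback sets out from 2 and 10, returns at 12, and makes the two bonds one at a time by known reactions.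
- Mannich-type α-methylenation of 2 (paraformaldehyde, diisopropylammonium trifluoroacetate, THF, reflux) with oxa-Michael closure should give 5-(benzyloxy)-7-methoxychroman-4-one F1.
- A second α-methylenation under the same conditions should give 5-(benzyloxy)-7-methoxy-3-methylidenechroman-4-one F2.
- Radical conjugate addition of the alkyl iodide of 10 to F2 (Zn dust, CuI (copper monoiodide), EtOH/H2O, ultrasound; the aryl iodide stays untouched) should give 5-(benzyloxy)-3-{3-[5-(benzyloxy)-2-iodophenoxy]-3-methylbutyl}-7-methoxychroman-4-one F3.
- Dehydrogenation with 2-iodoxybenzoic acid (DMSO, 70 °C) should give the corresponding 4H-chromen-4-one F4.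
- C2-zincation with TMPZnCl·LiCl (THF, rt) should give the chromon-2-ylzinc chloride F5, and intramolecular Negishi coupling (Pd(OAc)2, SPhos, 50 °C) closes the oxocine ring to 12.

Step 7. Substitution at the neopentyl-like carbon may be so slow that the alkoxyphosphonium salt decays by elimination or aryloxy migration before iodide attacks. The fallback sets out from 9 and returns at 10: triflation (Tf2O, pyridine, CH2Cl2, −78 °C) to 2-[5-(benzyloxy)-2-iodophenoxy]-2-methylpropyl trifluoromethanesulfonate F6, then Finkelstein displacement with NaI in acetone at room temperature. The much better leaving group should let direct substitution outrun ionisation.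

Step 5. Elimination of HBr from the tertiary bromo ester may outrun O-alkylation of the hindered ortho-iodophenoxide. The fallback sets out from 7 and returns at 9, bypassing 8: a Bargellini reaction (acetone, CHCl3, powdered NaOH, 0 °C to reflux) should give 2-[5-(benzyloxy)-2-iodophenoxy]-2-methylpropanoic acid F7, and BH3·THF reduces the acid to 9 without touching the aryl iodide.

**Further compounds**
F1 | step 8 | 5-(benzyloxy)-7-methoxychroman-4-one | COc1cc(OCc2ccccc2)c2C(=O)CCOc2c1
F2 | step 8 | 5-(benzyloxy)-7-methoxy-3-methylidenechroman-4-one | COc1cc(OCc2ccccc2)c2C(=O)C(=C)COc2c1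
F3 | step 8 | racemic 5-(benzyloxy)-3-{3-[5-(benzyloxy)-2-iodophenoxy]-3-methylbutyl}-7-methoxychroman-4-one | COc1cc(OCc2ccccc2)c2C(=O)C(CCC(C)(C)Oc3cc(OCc4ccccc4)ccc3I)COc2c1
F4 | step 8 | 5-(benzyloxy)-3-{3-[5-(benzyloxy)-2-iodophenoxy]-3-methylbutyl}-7-methoxy-4H-chromen-4-one | COc1cc(OCc2ccccc2)c2c(=O)c(CCC(C)(C)Oc3cc(OCc4ccccc4)ccc3I)coc2c1
F5 | step 8 | [5-(benzyloxy)-3-{3-[5-(benzyloxy)-2-iodophenoxy]-3-methylbutyl}-7-methoxy-4-oxo-4H-chromen-2-yl]zinc chloride | COc1cc(OCc2ccccc2)c2c(=O)c(CCC(C)(C)Oc3cc(OCc4ccccc4)ccc3I)c([Zn]Cl)oc2c1
F6 | step 7 | 2-[5-(benzyloxy)-2-iodophenoxy]-2-methylpropyl trifluoromethanesulfonate | FC(F)(F)S(=O)(=O)OCC(C)(C)Oc1cc(OCc2ccccc2)ccc1I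
F7 | step 5 | 2-[5-(benzyloxy)-2-iodophenoxy]-2-methylpropanoic acid | OC(=O)C(C)(C)Oc1cc(OCc2ccccc2)ccc1I
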